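The earlier runs and the new flask are calculated from invented constants, noise included.

Follow one molecule of starting complex through the flask and count the incoming ligand it costs. Its first exchange costs one ligand. It then stands at a fork as complex with one exchanged: it takes a second ligand, or it stops.

| setting | larch | cedar | flask |
|---|---|---|---|
| starting complex | 1 mM | 1 mM | 1.0 mM |
| incoming ligand | 1.4 mM | 2.2 mM | 1.00 mM |
| remark | run made earlier | run made earlier |  |
| time |  |  | 20 min |

| run | time / min | complex with two exchanged / % | complex with one exchanged / % |
|---|---|---|---|
| larch | 1.33 | 21.1 | 24.3 |
| larch | 2.50 | 25.3 | 21.4 |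
| larch | 5.00 | 31.7 | 20.4 |
| larch | 8.00 | 35.7 | 19.8 |
| larch | 15.0 | 42.1 | 19.8 |
| cedar | 1.33 | 28.8 | 18.8 |
| cedar | 4.00 | 37.0 | 11.3 |
| cedar | 8.00 | 47.5 | 9.5 |
| cedar | 12.0 | 56.4 | 7.4 |
| cedar | 15.0 | 59.9 | 5.1 |

(each reading ± 0.5 percentage points)

- equivalents of incoming ligand to starting complex, everything else as given, that leave most complex with two exchanged at 20 min
- the amount of complex with two exchanged then, in percent of the starting complex charged
- the amount of complex with two exchanged with the amounts as given

**Reading the fork.** If going on is a rate constant times [incoming ligand] and stopping takes no ligand, the odds at the fork grow in proportion to [incoming ligand]. So I divided complex with two exchanged by complex with one exchanged at the first reading, 1.33 min, and then by the ligand charge. The larch run gave 0.620 mM⁻¹ and the cedar run 0.696 mM⁻¹. These are readings with their scatter, and I kept the larch value, whose charge lies nearer the flask's.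

**The chance.** At the flask's 1.00 mM, those odds give a fork chance 0.383, the share of reacted starting complex that takes a second ligand.

**The ledger.** I took incoming ligand as the limiting reagent of the flask, consumed by the asked time. Each reacted complex then costs one ligand plus the fork chance, so complex with two exchanged equals the equivalents times the chance over one plus the chance. For the flask I reckoned 27.7%.

**The forecast.** The forecast gave 31% for the flask as charged and 72% at 5 equiv, a plateau “limited by the slow step, rather than a true maximum”, where my own reckoning for the flask was 27.7%.

**The result.** The flask gave 24.5%, and the best charge was 2.08 equiv, giving 66.3%.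

    starting complex + incoming ligand → leaving ligand + complex with one exchanged (k = 26.0 M⁻¹ s⁻¹)
    complex with one exchanged + incoming ligand → leaving ligand + complex with two exchanged (k = 22.0 M⁻¹ s⁻¹)
    complex with two exchanged + incoming ligand ⇌ leaving ligand + complex with three exchanged (K = 1.30, k = 16.0 M⁻¹ s⁻¹)
    crystals ⇌ leaving ligand, rate k4*(cs4 - [leaving ligand]) while solid is left; crystals form when [leaving ligand] > cs4 (solubility = 0.330 mM, k = 3.10 s⁻¹)
    complex with one exchanged ⇌ isomer of the product (K = 1.30, k = 0.0180 s⁻¹)

**At rest.** At 20.0 min the flask held 0.082% of its incoming ligand against 25% of its starting complex, so the ledger's assumption stood. The share of reacted starting complex standing as complex with two exchanged was 0.327, less than my chance of 0.383. For the neighbour flask with 2.5 mM of starting complex, the ledger at my chance gave 11.1%, but at 20.0 min that flask held 4.88%, a share of 0.139. Left ten times as long, the flask held 24.9% of complex with two exchanged, 0.40 percentage points above the 24.5% at the asked time.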